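**Retrosynthetic overview**
- Pendant lactone last: C5'–C4' bond from the C3 aldehyde and a chiral ester homoenolate (zinc, then titanium), under chelation control.
- Cyclopentene and fused lactone together: the C11–C12 and O–C14 bonds form in one carbene-catalysed homoenolate cyclisation of an allenyl aldehyde (on C1) onto an aldehyde (on C10); this is the key step.
- Allenal from the C1 ketone (alkynylation, then anti-SN2′ methyl cuprate); C11 aldehyde from a vinyl group (ozonolysis).
- C9a quaternary centre and C10 by iridium-catalysed branched allylation of a 2-amino-1,3-diketone enolate; azepanone by Dieckmann-type acylation.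
- Pyrrolidine ring and C3 from trans-4-hydroxy-L-prolinol; ring order: pyrrolidine (bought) → azepanone → cyclopentene + fused lactone → pendant lactone.

Atom labels: pyrrolo[1,2-a]azepine numbering is kept throughout (C1–C3, N4, C5–C8, C9 = ketone, C9a = N-bearing quaternary carbon); C10 = CH(Et) on C9a, C11 = CH–O, C12 = alkene carbon bonded to C1, C13 = CH(CH3), C14 = fused-lactone carbonyl; pendant lactone O1', C2' (C=O), C3' (CH3), C4', C5' (on C3). Target: 3S, 9aR, 10R, 11S, 13R, 3'S, 5'S.

Assumption: the five starting materials are taken as catalogue chemicals; the C1 carbinol centre of the alkynylation products and the allene axis are left open in the SMILES because both are erased in the ring closure.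

Step 1
Reactants: 1 (3R,5S)-5-(hydroxymethyl)pyrrolidin-3-ol hydrochloride (trans-4-hydroxy-L-prolinol hydrochloride); 2 methyl 5-bromopentanoate
Product: 3 methyl 5-[(2S,4R)-4-hydroxy-2-(hydroxymethyl)pyrrolidin-1-yl]pentanoate
Conditions: K2CO3 (2.2 equiv), MeCN, 60 °C
Reagents that add atoms: none
Why: SN2 N-alkylation, the secondary amine being far more nucleophilic than either hydroxyl; no new stereocentre (C3 comes from the chiral pool).

Step 2
Reactants: 3 methyl 5-[(2S,4R)-4-hydroxy-2-(hydroxymethyl)pyrrolidin-1-yl]pentanoate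
Product: 4 methyl 5-[(2S,4R)-2-({[tert-butyl(dimethyl)silyl]oxy}methyl)-4-hydroxypyrrolidin-1-yl]pentanoate
Conditions: tert-butyldimethylsilyl chloride (1.05 equiv), imidazole, CH2Cl2, 0 °C
Reagents that add atoms: tert-butyldimethylsilyl chloride, CC(C)(C)[Si](C)(C)Cl
Why: silyl ether formation; the bulky silyl chloride takes the primary hydroxyl and leaves the ring secondary hydroxyl free for oxidation.

Step 3
Reactants: 4 methyl 5-[(2S,4R)-2-({[tert-butyl(dimethyl)silyl]oxy}methyl)-4-hydroxypyrrolidin-1-yl]pentanoate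
Product: 5 methyl 5-[(2S)-2-({[tert-butyl(dimethyl)silyl]oxy}methyl)-4-oxopyrrolidin-1-yl]pentanoate
Conditions: (COCl)2, DMSO, CH2Cl2, −78 °C; Et3N, −78 → 0 °C
Reagents that add atoms: none
Why: Swern oxidation of the only free alcohol; tertiary amine, ester and silyl ether are inert and C3 is not α to the new ketone.

Step 4
Reactants: 6 (E)-pent-2-en-1-ol
Product: 7 methyl (E)-pent-2-en-1-yl carbonate
Conditions: methyl chloroformate, pyridine, CH2Cl2, 0 °C
Reagents that add atoms: methyl chloroformate, COC(=O)Cl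
Why: O-acylation of the allylic alcohol installs the leaving group for the iridium allylation; alkene geometry is retained.

Step 5
Reactants: 5 methyl 5-[(2S)-2-({[tert-butyl(dimethyl)silyl]oxy}methyl)-4-oxopyrrolidin-1-yl]pentanoate; 7 methyl (E)-pent-2-en-1-yl carbonate
Product: 9 (3S,9aS)-3-({[tert-butyl(dimethyl)silyl]oxy}methyl)-9a-[(3S)-pent-1-en-3-yl]hexahydro-1H-pyrrolo[1,2-a]azepine-1,9(2H)-dione, via potassium diketonate 8 (not isolated)
Conditions: KOtBu (1.1 equiv), THF, 0 °C → rt; then 7 (1.3 equiv), [Ir(cod)Cl]2 (2 mol %), N,N-bis(1-phenylethyl)dinaphtho[2,1-d:1′,2′-f][1,3,2]dioxaphosphepin-4-amine (4 mol %, the antipode that gives 10S), 1,5,7-triazabicyclo[4.4.0]dec-5-ene (TBD, 10 mol %), rt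
Reagents that add atoms: none
Why: Dieckmann-type (Claisen) C-acylation, in which only the N-bound α-carbon can reach the ester in a fused seven-membered ring and the stable 2-amino-1,3-diketonate 8 drives the equilibrium, followed in the same flask (the free enol is an air-sensitive aminoreductone) by iridium-catalysed branched-selective allylic alkylation, where the ligand fixes the allylic centre C10 and the allyl unit enters C9a trans to the C3 silyloxymethyl group.

Step 6
Reactants: 9 (3S,9aS)-3-({[tert-butyl(dimethyl)silyl]oxy}methyl)-9a-[(3S)-pent-1-en-3-yl]hexahydro-1H-pyrrolo[1,2-a]azepine-1,9(2H)-dione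
Product: 11 (3S,9aS)-3-({[tert-butyl(dimethyl)silyl]oxy}methyl)-9a-[(2R)-1,1-dimethoxybutan-2-yl]hexahydro-1H-pyrrolo[1,2-a]azepine-1,9(2H)-dione, via aldehyde 10 (not isolated)
Conditions: O3, CF3CO2H (1.1 equiv), CH2Cl2/MeOH, −78 °C; Me2S, → rt; then HC(OMe)3, pyridinium p-toluenesulfonate (cat.), rt
Reagents that add atoms: ozone, [O-][O+]=O (oxygen of 10); trimethyl orthoformate, COC(OC)OC (methoxy groups of 11)
Why: ozonolysis of the only alkene (amine masked as its trifluoroacetate salt) with reductive work-up, then mild acetalisation of the aldehyde; the two α-quaternary ketones and the silyl ether survive, and C10 keeps its configuration.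

Step 7
Reactants: 11 (3S,9aS)-3-({[tert-butyl(dimethyl)silyl]oxy}methyl)-9a-[(2R)-1,1-dimethoxybutan-2-yl]hexahydro-1H-pyrrolo[1,2-a]azepine-1,9(2H)-dione; 12 3,3-diethoxyprop-1-yne
Product: 15 (3S,9aR)-3-({[tert-butyl(dimethyl)silyl]oxy}methyl)-1-(3,3-diethoxyprop-1-yn-1-yl)-9a-[(2R)-1,1-dimethoxybutan-2-yl]-9-oxooctahydro-1H-pyrrolo[1,2-a]azepin-1-yl methyl carbonate (C1 epimers), via lithium acetylide 13 (not isolated), via lithium alkoxide 14 (not isolated)
Conditions: 12, n-BuLi, THF, −78 °C; 11, −78 °C; methyl chloroformate, −78 → −20 °C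
Reagents that add atoms: methyl chloroformate, COC(=O)Cl
Why: 1,2-addition of a lithium acetylide to the more electrophilic five-ring ketone C1 (a pyrrolidin-3-one carbonyl should add nucleophiles faster than the cycloheptanone-type C9 carbonyl), with cold trapping of the tertiary alkoxide before retro-aldol cleavage; the new C1 centre is not controlled and is erased in step 8.

Step 8
Reactants: 15 (3S,9aR)-3-({[tert-butyl(dimethyl)silyl]oxy}methyl)-1-(3,3-diethoxyprop-1-yn-1-yl)-9a-[(2R)-1,1-dimethoxybutan-2-yl]-9-oxooctahydro-1H-pyrrolo[1,2-a]azepin-1-yl methyl carbonate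
Product: 16 (3S,9aR)-3-({[tert-butyl(dimethyl)silyl]oxy}methyl)-1-(3,3-diethoxy-2-methylprop-1-en-1-ylidene)-9a-[(2R)-1,1-dimethoxybutan-2-yl]octahydro-9H-pyrrolo[1,2-a]azepin-9-one
Conditions: Me2CuLi (from MeLi and CuI, 2.5 equiv), Et2O, −78 → −40 °C
Reagents that add atoms: lithium dimethylcuprate, [Li+].C[Cu-]C
Why: anti-SN2′ substitution of the tertiary propargylic carbonate by the cuprate builds the tetrasubstituted allene and its methyl group together; the C9 ketone is too slow for Me2CuLi at low temperature and the allene axis need not be controlled.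

Step 9
Reactants: 16 (3S,9aR)-3-({[tert-butyl(dimethyl)silyl]oxy}methyl)-1-(3,3-diethoxy-2-methylprop-1-en-1-ylidene)-9a-[(2R)-1,1-dimethoxybutan-2-yl]octahydro-9H-pyrrolo[1,2-a]azepin-9-one
Product: 17 (2R)-2-[(3S,9aR)-3-(hydroxymethyl)-1-(2-methyl-3-oxoprop-1-en-1-ylidene)-9-oxooctahydro-9aH-pyrrolo[1,2-a]azepin-9a-yl]butanal
Conditions: CF3CO2H/H2O/THF (2:1:4), 0 °C → rt
Reagents that add atoms: water, O
Why: acid hydrolysis frees both aldehydes and the primary alcohol at once; trifluoroacetate is too poor a nucleophile to add to the allenal, and C10 (α to the new aldehyde) does not enolise appreciably in cold acid.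

Step 10
Reactants: 17 (2R)-2-[(3S,9aR)-3-(hydroxymethyl)-1-(2-methyl-3-oxoprop-1-en-1-ylidene)-9-oxooctahydro-9aH-pyrrolo[1,2-a]azepin-9a-yl]butanal
Product: 19 (3S,9aR,10R,11S,13R)-tetracyclic keto lactone alcohol (target skeleton carrying CH2OH on C3), via Breslow intermediate 18 (not isolated)
Conditions: 2-mesityl-6,7-dihydro-5H-pyrrolo[2,1-c][1,2,4]triazol-2-ium chloride (15 mol %), iPr2NEt (30 mol %), THF (0.02 M), 40 °C
Reagents that add atoms: none
Why: Proposed new method: carbene-catalysed homoenolate annulation of an allenal with a tethered aldehyde — the carbene adds to the allenyl aldehyde (the neopentyl-type C11 aldehyde is too hindered to compete) and proton transfer gives Breslow intermediate 18, whose enaminol is conjugated with the C12=C13 π bond so that the central allene carbon C12 becomes nucleophilic; that π lobe lies in the plane of the C1 substituents and points at the C11 aldehyde held on C9a, so C12 attacks C11 in a 5-exo closure that leaves C1=C12 as the ring alkene, the enol azolium is protonated at C13, and the C11 alkoxide acylates itself on the acyl azolium to release the carbene and the γ-lactone (much faster than any reaction of the remote CH2OH); the C11 oxygen should form trans to the C10 ethyl group, C13 is set by protonation on the convex face and remains correctable under the amine base because C13–H is allylic and α to the lactone (the natural cis-α,γ-disubstituted lactone is expected to be the more stable epimer), and both allene diastereomers converge because the axis is destroyed; closest known reaction type: carbene-catalysed homoenolate addition of enals to aldehydes or tethered ketones giving γ-butyrolactones.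

Step 11
Reactants: 19 (3S,9aR,10R,11S,13R)-tetracyclic keto lactone alcohol
Product: 20 (3S,9aR,10R,11S,13R)-tetracyclic keto lactone aldehyde (CHO on C3)
Conditions: Dess–Martin periodinane (1,1,1-triacetoxy-1,1-dihydro-1,2-benziodoxol-3(1H)-one), CH2Cl2, 0 °C → rt
Reagents that add atoms: none
Why: Dess–Martin oxidation of the only alcohol (any hemiketal with C9 reopens under the acetic acid released); the unbuffered medium keeps the amine protonated, which limits epimerisation of the α-amino aldehyde at C3, and the aldehyde is used crude.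

Step 12
Reactants: 20 (3S,9aR,10R,11S,13R)-tetracyclic keto lactone aldehyde; 21 methyl (2R)-3-bromo-2-methylpropanoate
Product: 25 CNP0315436.2 (3S,9aR,10R,11S,13R,3'S,5'S), via organozinc bromide 22 (not isolated), via trichlorotitanium homoenolate 23 (not isolated), via hydroxy ester 24 (not isolated)
Conditions: 21, Zn, LiCl, THF, 40 °C; solvent change to CH2Cl2; TiCl4, −78 °C; 20, −78 → −40 °C; aq. NaHCO3; then pyridinium p-toluenesulfonate, CH2Cl2, rt
Reagents that add atoms: none
Why: zinc insertion gives a β-zincated ester (ester homoenolate) whose transmetalation to the trichlorotitanium homoenolate allows aldehyde-selective addition (the C9 ketone and the lactone do not react) under Cram chelation control — titanium bridges N4 and the aldehyde oxygen and the nucleophile enters past the C3 hydrogen — setting 5'S syn to N4, while 3'S is carried in from 21; mild acid then closes the γ-lactone.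

**Compound list**
1 | (3R,5S)-5-(hydroxymethyl)pyrrolidin-3-ol hydrochloride | OC[C@@H]1C[C@@H](O)CN1.Cl | starting material
2 | methyl 5-bromopentanoate | COC(=O)CCCCBr | starting material
3 | methyl 5-[(2S,4R)-4-hydroxy-2-(hydroxymethyl)pyrrolidin-1-yl]pentanoate | OC[C@@H]1C[C@@H](O)CN1CCCCC(=O)OC | intermediate
4 | methyl 5-[(2S,4R)-2-({[tert-butyl(dimethyl)silyl]oxy}methyl)-4-hydroxypyrrolidin-1-yl]pentanoate | CC(C)(C)[Si](C)(C)OC[C@@H]1C[C@@H](O)CN1CCCCC(=O)OC | intermediate
5 | methyl 5-[(2S)-2-({[tert-butyl(dimethyl)silyl]oxy}methyl)-4-oxopyrrolidin-1-yl]pentanoate | CC(C)(C)[Si](C)(C)OC[C@@H]1CC(=O)CN1CCCCC(=O)OC | intermediate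
6 | (E)-pent-2-en-1-ol | CC/C=C/CO | starting material
7 | methyl (E)-pent-2-en-1-yl carbonate | CC/C=C/COC(=O)OC | intermediate
8 | potassium (3S)-3-({[tert-butyl(dimethyl)silyl]oxy}methyl)-1-oxo-2,3,5,6,7,8-hexahydro-1H-pyrrolo[1,2-a]azepin-9-olate | [K+].[O-]C1=C2C(=O)C[C@@H](CO[Si](C)(C)C(C)(C)C)N2CCCC1 | intermediate
9 | (3S,9aS)-3-({[tert-butyl(dimethyl)silyl]oxy}methyl)-9a-[(3S)-pent-1-en-3-yl]hexahydro-1H-pyrrolo[1,2-a]azepine-1,9(2H)-dione | CC[C@@H](C=C)[C@]12C(=O)C[C@@H](CO[Si](C)(C)C(C)(C)C)N1CCCCC2=O | intermediate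
10 | (2R)-2-[(3S,9aS)-3-({[tert-butyl(dimethyl)silyl]oxy}methyl)-1,9-dioxooctahydro-9aH-pyrrolo[1,2-a]azepin-9a-yl]butanal | CC[C@@H](C=O)[C@]12C(=O)C[C@@H](CO[Si](C)(C)C(C)(C)C)N1CCCCC2=O | intermediate
11 | (3S,9aS)-3-({[tert-butyl(dimethyl)silyl]oxy}methyl)-9a-[(2R)-1,1-dimethoxybutan-2-yl]hexahydro-1H-pyrrolo[1,2-a]azepine-1,9(2H)-dione | CC[C@@H](C(OC)OC)[C@]12C(=O)C[C@@H](CO[Si](C)(C)C(C)(C)C)N1CCCCC2=O | intermediate
12 | 3,3-diethoxyprop-1-yne | C#CC(OCC)OCC | starting material
13 | lithium 3,3-diethoxyprop-1-yn-1-ide | [Li+].[C-]#CC(OCC)OCC | intermediate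
14 | lithium (3S,9aR)-3-({[tert-butyl(dimethyl)silyl]oxy}methyl)-1-(3,3-diethoxyprop-1-yn-1-yl)-9a-[(2R)-1,1-dimethoxybutan-2-yl]-9-oxooctahydro-1H-pyrrolo[1,2-a]azepin-1-olate (C1 epimers) | CC[C@@H](C(OC)OC)[C@]12C([O-])(C#CC(OCC)OCC)C[C@@H](CO[Si](C)(C)C(C)(C)C)N1CCCCC2=O.[Li+] | intermediate
15 | (3S,9aR)-3-({[tert-butyl(dimethyl)silyl]oxy}methyl)-1-(3,3-diethoxyprop-1-yn-1-yl)-9a-[(2R)-1,1-dimethoxybutan-2-yl]-9-oxooctahydro-1H-pyrrolo[1,2-a]azepin-1-yl methyl carbonate (C1 epimers) | CC[C@@H](C(OC)OC)[C@]12C(OC(=O)OC)(C#CC(OCC)OCC)C[C@@H](CO[Si](C)(C)C(C)(C)C)N1CCCCC2=O | intermediate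
16 | (3S,9aR)-3-({[tert-butyl(dimethyl)silyl]oxy}methyl)-1-(3,3-diethoxy-2-methylprop-1-en-1-ylidene)-9a-[(2R)-1,1-dimethoxybutan-2-yl]octahydro-9H-pyrrolo[1,2-a]azepin-9-one (allene axis open) | CC[C@@H](C(OC)OC)[C@]12C(=C=C(C)C(OCC)OCC)C[C@@H](CO[Si](C)(C)C(C)(C)C)N1CCCCC2=O | intermediate
17 | (2R)-2-[(3S,9aR)-3-(hydroxymethyl)-1-(2-methyl-3-oxoprop-1-en-1-ylidene)-9-oxooctahydro-9aH-pyrrolo[1,2-a]azepin-9a-yl]butanal | CC[C@@H](C=O)[C@]12C(=C=C(C)C=O)C[C@@H](CO)N1CCCCC2=O | intermediate
18 | Breslow intermediate: enaminol formed from the allenyl aldehyde of 17 and 2-mesityl-6,7-dihydro-5H-pyrrolo[2,1-c][1,2,4]triazol-3-ylidene | CC[C@@H](C=O)[C@]12C(=C=C(C)C(O)=C3N(c4c(C)cc(C)cc4C)N=C4CCCN34)C[C@@H](CO)N1CCCCC2=O | intermediate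
19 | (3S,9aR,10R,11S,13R)-tetracyclic keto lactone alcohol (CH2OH on C3) | CC[C@H]1[C@@H]2OC(=O)[C@H](C)C2=C2C[C@@H](CO)N3CCCCC(=O)[C@]213 | intermediate
20 | (3S,9aR,10R,11S,13R)-tetracyclic keto lactone aldehyde (CHO on C3) | CC[C@H]1[C@@H]2OC(=O)[C@H](C)C2=C2C[C@@H](C=O)N3CCCCC(=O)[C@]213 | intermediate
21 | methyl (2R)-3-bromo-2-methylpropanoate | COC(=O)[C@@H](C)CBr | starting material
22 | bromo[(2R)-3-methoxy-2-methyl-3-oxopropyl]zinc | COC(=O)[C@@H](C)C[Zn]Br | intermediate
23 | trichloro[(2R)-3-methoxy-2-methyl-3-oxopropyl]titanium | COC(=O)[C@@H](C)C[Ti](Cl)(Cl)Cl | intermediate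
24 | methyl (2S,4S)-4-hydroxy-2-methyl-4-[(3S,9aR,10R,11S,13R)-tetracyclic keto lactone-3-yl]butanoate | CC[C@H]1[C@@H]2OC(=O)[C@H](C)C2=C2C[C@@H]([C@@H](O)C[C@H](C)C(=O)OC)N3CCCCC(=O)[C@]213 | intermediate
25 | CNP0315436.2 (3S,9aR,10R,11S,13R,3'S,5'S) | CC[C@H]1[C@@H]2OC(=O)[C@H](C)C2=C2C[C@@H]([C@@H]3C[C@H](C)C(=O)O3)N3CCCCC(=O)[C@]213 | target

**Step count**
Total: 12 steps. Longest linear sequence: 11 steps (steps 1–3 and 5–12; step 4 is a one-step branch).

**Steps most likely to fail**

Step 10, the ring closure. The α-methyl group may slow carbene addition, the allenal may isomerise to a dienal, or C8 may undergo aldol addition to the C11 aldehyde. The fallback replaces the carbene by a reductive ketyl cyclisation onto an allenoate; it sets out from 11 and returns at 19. Lithiated 3,3,3-triethoxyprop-1-yne (n-BuLi, THF, −78 °C) is added to 11 and the alkoxide is trapped with methyl chloroformate to give the propargylic carbonate ortho ester F1. Me2CuLi converts it by anti-SN2′ substitution into the allenyl ortho ester F2. CF3CO2H/H2O/THF then unmasks aldehyde, alcohol and ester to give the ethyl allenoate aldehyde F3. SmI2 (2.2 equiv) with t-BuOH in THF at −78 °C forms the C11 ketyl, which adds to the central allene carbon; the samarium alkoxide lactonises and the route is rejoined at 19. The C9 ketone is the main hazard under SmI2 (α-amino ketones can lose nitrogen) and is expected to be partly masked as its hemiketal with the free CH2OH.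

Step 7, addition to C1 in the presence of the C9 ketone. The two ketones may not be told apart, or the adduct may fragment. The fallback masks C9 internally; it sets out from 11 and returns at 17. Camphorsulfonic acid in MeOH with HC(OMe)3 removes the silyl group and ties C9 to the freed hydroxymethyl group (which is cis to C9 on the pyrrolidine) as the bridged cyclic methyl ketal F4. Alkynylation and chloroformate trapping as in step 7 now meet only the C1 ketone and give the propargylic carbonate F5. Me2CuLi gives the allene F6. The hydrolysis of step 9 opens ketal and acetals together and returns to 17.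

Step 5, the Dieckmann closure and allylation. The seven-membered acylation may be slow, or the iridium step may give linear product or the wrong face. The fallback moves the allyl group from nitrogen to carbon by a sigmatropic shift; it sets out from 5 and returns at 9. KOtBu in THF followed by an acetic acid quench gives the enolised diketone F7, kept under argon. (E)-1-Bromopent-2-ene in MeCN quaternises N4 trans to the C3 substituent to give the ammonium bromide F8. K2CO3 forms the ammonium ylide F9, whose [2,3]-sigmatropic rearrangement delivers the transposed pentenyl group to C9a on the face it occupied on nitrogen, giving 9; the C10 configuration then depends on the envelope transition state and would have to be checked.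

Further compounds
F1 | step 10 | (3S,9aR)-3-({[tert-butyl(dimethyl)silyl]oxy}methyl)-9a-[(2R)-1,1-dimethoxybutan-2-yl]-9-oxo-1-(3,3,3-triethoxyprop-1-yn-1-yl)octahydro-1H-pyrrolo[1,2-a]azepin-1-yl methyl carbonate (C1 epimers) | CC[C@@H](C(OC)OC)[C@]12C(OC(=O)OC)(C#CC(OCC)(OCC)OCC)C[C@@H](CO[Si](C)(C)C(C)(C)C)N1CCCCC2=O
F2 | step 10 | (3S,9aR)-3-({[tert-butyl(dimethyl)silyl]oxy}methyl)-9a-[(2R)-1,1-dimethoxybutan-2-yl]-1-(3,3,3-triethoxy-2-methylprop-1-en-1-ylidene)octahydro-9H-pyrrolo[1,2-a]azepin-9-one | CC[C@@H](C(OC)OC)[C@]12C(=C=C(C)C(OCC)(OCC)OCC)C[C@@H](CO[Si](C)(C)C(C)(C)C)N1CCCCC2=O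
F3 | step 10 | ethyl 3-[(3S,9aR)-3-(hydroxymethyl)-9-oxo-9a-[(2R)-1-oxobutan-2-yl]hexahydro-1H-pyrrolo[1,2-a]azepin-1(2H)-ylidene]-2-methylprop-2-enoate | CC[C@@H](C=O)[C@]12C(=C=C(C)C(=O)OCC)C[C@@H](CO)N1CCCCC2=O
F4 | step 7 | bridged C9 methyl ketal of desilylated 11 (C9 joined through oxygen to the C3 CH2 group; C1 ketone and C11 dimethyl acetal kept) | CC[C@@H](C(OC)OC)[C@]12C(=O)C[C@H]3CO[C@]2(OC)CCCCN13
F5 | step 7 | C1 (3,3-diethoxyprop-1-yn-1-yl) methyl carbonate of F4 (C1 epimers) | CC[C@@H](C(OC)OC)[C@]12C(OC(=O)OC)(C#CC(OCC)OCC)C[C@H]3CO[C@]2(OC)CCCCN13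
F6 | step 7 | C1 (3,3-diethoxy-2-methylprop-1-en-1-ylidene) allene of the bridged ketal series | CC[C@@H](C(OC)OC)[C@]12C(=C=C(C)C(OCC)OCC)C[C@H]3CO[C@]2(OC)CCCCN13
F7 | step 5 | (3S)-3-({[tert-butyl(dimethyl)silyl]oxy}methyl)-9-hydroxy-2,3,5,6,7,8-hexahydro-1H-pyrrolo[1,2-a]azepin-1-one (enol form of the 1,9-dione) | OC1=C2C(=O)C[C@@H](CO[Si](C)(C)C(C)(C)C)N2CCCC1
F8 | step 5 | N4-[(E)-pent-2-en-1-yl]ammonium bromide of F7 (allyl group trans to the C3 substituent) | [Br-].OC1=C2C(=O)C[C@@H](CO[Si](C)(C)C(C)(C)C)[N@@+]2(C/C=C/CC)CCCC1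
F9 | step 5 | ammonium ylide (9-olate zwitterion) of F8 | [O-]C1=C2C(=O)C[C@@H](CO[Si](C)(C)C(C)(C)C)[N@@+]2(C/C=C/CC)CCCC1
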